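(The readings are calculated with made-up constants, noise included.)

Time in a flask means little until I count it in lifetimes of Q, so the number I want for each run is the rate constant of Q → Z multiplied by the time.

| flask | L | temperature | remark | time |
|---|---|---|---|---|
| red | 0.41 M | 10 °C | run made earlier |  |
| green | 1.6 M | 30 °C | run made earlier |  |
| winter | 0.82 M | 25 °C |  | 1.5 h |
| noon | 0.82 M | 35 °C |  | 1.5 h |

| run | time / min | Q / % | L / % |
|---|---|---|---|
| red | 30.0 | 27.6 | 56.7 |
| red | 50.0 | 39.3 | 41.6 |
| red | 80.0 | 49.4 | 26.4 |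
| red | 120 | 58.3 | 16.0 |
| green | 4.00 | 38.7 | 27.2 |
| green | 10.0 | 52.5 | 8.8 |
| green | 25.0 | 57.9 | 4.3 |
| green | 50.0 | 51.6 | 2.6 |

(scatter of a reading: 0.5 percentage points)

- which of the two there is more of at the end, winter (Z / Q)
- which of the two there is more of at the end, noon (Z / Q)
- final Q, as a percentage of the L charged, in winter
- final Q, as a percentage of the L charged, in noon

I have two ways to that constant, k3, in the green run. The plain way reads the late fall of Q, from 25.0 min to 50.0 min, as a pure decay and gives 0.00461 min⁻¹. The other way takes the top of Q to lie near 25.0 min; at a top Q is made as fast as it goes, so k3/k1 = [L]/[Q], read there as 0.0743, a selectivity factor. With that factor, the gain in Q from 4.00 min to 10.0 min gives k1 = 0.157 min⁻¹, hence k3 = 0.0117 min⁻¹.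

The two ways part, and the plain way cheats: in the late window L still feeds about 13.6 % of the charge into Q, more than the visible fall of 6.3 percentage points. Adding that feed back gives 0.0145 min⁻¹ against 0.0117 min⁻¹ from the top; both rest on the same k1, so this shows me the size and is no full check, and I keep the value from the top.

The red run gives k1 = 0.0125 min⁻¹. I assume the factor holds at each temperature and that ln k runs straight with temperature. So k3 is 0.00621 min⁻¹ in winter and 0.0220 min⁻¹ in noon.

The turnover count, k3 times the time, is 0.559 in winter and 1.98 in noon. A charge turned into Q at once keeps a fraction exp(−n), which is 57.2 % and 13.8 %. In that picture Z overtakes Q at n = 0.693, so I expect Q ahead in winter, whose count is less than that, and Z ahead in noon, whose count is more.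

The forecast says Q in winter with 56 % (50 % to 62 %) and Z in noon with 12 % (7 % to 19 %), reasoning that “Q falls late in green, giving Q→Z”.

The flask gives Q 53.6 % against Z 32.7 % in winter, and Q 15.1 % against Z 84.7 % in noon, so the forecast holds.

    L → Q (k = 0.00165 s⁻¹, Ea = 98.0 kJ mol⁻¹)
    2 L ⇌ E (K = 5.20 L mol⁻¹, k = 8.89 × 10⁻⁴ L mol⁻¹ s⁻¹, Ea = 76.0 kJ mol⁻¹, ΔH = −53.0 kJ mol⁻¹)
    Q → Z (k = 1.08 × 10⁻⁴ s⁻¹, Ea = 98.0 kJ mol⁻¹)
    2 L → G (k = 6.48 × 10⁻⁷ L mol⁻¹ s⁻¹, Ea = 83.0 kJ mol⁻¹)
    (constants at 25 °C)

Winter's Q lies 3.6 points under exp(−n), with E still at 12.3 %, while noon's lies 1.3 points above it. Noon's Q moves by 6 points at 1.25 h or 1.87 h. Now take winter kept at 50 °C: the same step per degree gives a count of 13.2, so exp(−n) is <0.001 %. That flask holds Q 0 % and Z >99.9 %.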